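## Analysis of the target

The target 19 is a flavone, a 4H-chromen-4-one in which the benzo ring A (C4a to C8a) is fused to the pyranone ring C (O1, C2, C3, C4) and the aryl ring B sits on C2. It has no stereocenter and no double bond of open geometry, so the task is to place and tell apart oxygens, not to control configuration. Besides O1 and the carbonyl there are four oxygen substituents, a methyl ether on C3 and free hydroxyls on C5, C7 and C4', so only the C3 oxygen may carry carbon at the end. Ring B bears two 3-methylbut-2-enyl (prenyl) groups at C3' and C5' that flank the C4' hydroxyl; this ortho-prenyl phenol closes to a 2,2-dimethylchroman with acid, and the trisubstituted alkenes rule out hydrogenolysis, strong oxidants and electrophilic halogen late in the route. Ring A has the phloroglucinol pattern, which as a phenol or phenol ether is very electron-rich, prone to C-alkylation and slow to acylate between two ortho oxygens. The difficulty therefore lies in the end game: ring C must be closed and three phenols set free without acid and without reagents that add to alkenes. The plan rests on one feature: O1 on C8a and the oxygens on C5 and C7 all stand ortho or para to the C4 carbonyl, so each of these three C–O bonds can be made by displacing fluorine from a ring A that starts as a 2,4,6-trifluorobenzoyl unit activated by that carbonyl.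

## Retrosynthetic reasoning

**19 from 18.** The three phenolic oxygens (O5, O7, O4') are masked as allyl ethers in 18. An allyl ether is ionised by zerovalent palladium under neutral conditions, with no acid to cyclise the prenyl phenol and no oxidant or hydrogen to touch the prenyl alkenes. On O5 and O7 the allyl group is simply the carbon part of the oxygen nucleophile 14 that brings these oxygens in, so one kind of group and one removal step serve all three positions.

**18 from 13 and 14.** Three bonds are cut: O1–C8a, C5–O and C7–O. Cutting on the ring A side of each oxygen makes the ring A carbons electrophilic, which is possible because all three are ortho or para to C4=O. The usual cut at C2–O1 would demand a ring A that carries all three oxygens before ring closure, and an acid-driven dehydration. Forward, the enolate 15 of diketone 13 must close ring C through oxygen to give 16, and the alkoxide of 14 must then replace the fluorine on C7 (17) and on C5 (18). The gain is that ring A is bought as the symmetric acid chloride 11, and that the C3 methyl ether is present from the start, so four oxygens never have to be distinguished by selective alkylation. The forward reaction has to keep the order: closure first, alkoxide second.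

**13 from 10 and 11.** The C3–C4 bond is cut. Only ketone 10 can enolise and 11 has no α-hydrogen, so acylation of enolate 12 can give only one crossed product. This places the trifluorophenyl ketone directly next to the methoxy-bearing carbon.

**10 from 6 and 7.** The bond between ring B (C1') and the future C2 carbonyl is cut. Aryllithium 8, formed from bromide 6, adds to the Weinreb amide 7 and stops at the ketone stage through chelate 9. The amide supplies C2, C3 and the O3 methyl group as one bought piece.

**6 from 4 and 5.** The O4'–allyl bond is cut, an ordinary phenol alkylation. The free phenol is needed in the step before and must be capped before metalation.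

**4 from 1 and 2.** The two aryl–CH2 bonds ortho to the hydroxyl are cut, passing through the monoalkylated phenol 3. The bromine of 1 blocks the para position during C-alkylation and later becomes the handle for the lithiation.

## Alternatives that were turned down

**Alternative 1: carbonylative three-component assembly of the diketone.**
- Disconnection: C4a–C4 and C3–C4 are both cut. C4 comes from carbon monoxide A2, ring A from the symmetric iodide 2-iodo-1,3,5-tris(methoxymethoxy)benzene A1, and C2, C3 and ring B from the ketone 2-methoxy-1-[4-(methoxymethoxy)-3,5-bis(3-methylbut-2-enyl)phenyl]ethanone A3.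
- Forward key step: zerovalent palladium inserts into the C–I bond of A1, A2 inserts to give an aroyl palladium species, and this acylates the enolate of A3 at carbon to give the diketone A4.
- For it: it is fully convergent, A1 is symmetric so no regiochemistry arises, and the ring A oxygens are in place from the start. Its longest linear sequence is no longer than that of the chosen route. It is stronger in one respect: it never has to force a nucleophile onto a ring that grows more electron-rich with each substitution.
- Against it: A1 is electron-rich and substituted at both ortho positions, so oxidative addition and acyl transfer from a crowded aroyl palladium to a fully substituted enolate carbon are both slow. That opens the way to direct α-arylation of A3 without uptake of A2, and to O-acylation. The decisive point is what follows A4. Ring C can close only after an ortho oxygen of ring A is unmasked, and cyclodehydration plus removal of four methoxymethyl groups needs protic acid. At that stage the C4' phenol, once free, sits between two prenyl groups and cyclises to a chroman under the same conditions.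
- Comparison: the chosen route gives up the pre-installed oxygens, but it closes ring C with carbonate and frees the phenols with neutral palladium chemistry, so no acid meets the prenyl phenol.

**Alternative 2: pinacol closure of ring C.**
- Disconnection: C3–C4, leading back to the dialdehyde 2-[2-formyl-3,5-bis(methoxymethoxy)phenoxy]-2-[4-(methoxymethoxy)-3,5-bis(3-methylbut-2-enyl)phenyl]acetaldehyde A5 (racemic), in which O1–C2 already links the two halves.
- Forward key step: samarium diiodide A6 (SmI2) reduces the aromatic aldehyde of A5 to a ketyl, which adds to the neighbouring aliphatic aldehyde. A samarium bridge between the two oxygens makes the 3,4-diol cis, and the C2 aryl group takes the position trans to O3, giving the chromane-3,4-diol A7.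
- For it: the ring-forming event with A6 is mild, neutral and indifferent to the prenyl alkenes, and its relative configuration is predictable. Taken alone, it is a gentler closure than a sequence of three substitutions on an arene.
- Against it: the target has no stereocenter, so the three centres of A7 are made only to be destroyed. A7 lies four electrons below the 3-oxygenated chromone, and both carbinol carbons and C2–H must be oxidised in the presence of two trisubstituted alkenes and an electron-rich ring A. O3 must then be methylated, and three methoxymethyl groups removed with acid next to the prenyl groups. A5 is an α-aryloxy arylacetaldehyde with a doubly activated α-hydrogen, hard to make and to keep, and its synthesis needs an ether bond from a hindered, hydrogen-bonded salicylaldehyde oxygen to a benzylic carbon.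
- Comparison: after the key step it is clearly longer (oxidation, methylation and deprotection against one deprotection). The chosen route brings C3 in with its methyl ether at the final oxidation level, so no redox step or selective alkylation follows ring closure.

**Alternative 3: benzannulation of ring A.**
- Disconnection: C5–C6, C7–C8 and C4a–C5, so that ring A is built onto a finished ring C. The partners are the diazoketone 6-(2-diazoacetyl)-3-methoxy-2-[4-(methoxymethoxy)-3,5-bis(3-methylbut-2-enyl)phenyl]-4H-pyran-4-one A8 and (ethynyloxy)tri(propan-2-yl)silane A9.
- Forward key step (Danheiser benzannulation): irradiation of A8 triggers a Wolff rearrangement. The resulting ketene adds to A9 in a [2+2] sense, the cyclobutenone opens (4π), and the dienyl ketene closes (6π) and tautomerises to the phenol A10, with the C5 hydroxyl free and the C7 oxygen silylated.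
- For it: ring A is formed with complete regiocontrol under neutral conditions, and O5 and O7 come out differentiated, which the chosen route cannot offer.
- Against it: that differentiation has no use here, because both hydroxyls are free in the target. A8 gathers ring B, the C3 methoxy group and a diazoacetyl group on one fully substituted pyranone, and there is no short entry to such a ring. The 6π closure must draw on the C4a=C8a bond of a cross-conjugated pyranone, and the pyranone absorbs the light and has photochemistry of its own. A9 is a sensitive reagent. The end still needs fluoride and then acid for the methoxymethyl ether on the prenyl-flanked phenol of A10.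
- Comparison: the chosen route buys ring A as the symmetric acid chloride 11, needs no photochemistry and is several steps shorter.

Key step: step 5

Remark on the chemistry: 13 is written as the diketo form; it should be partly enolised, its C2 centre is racemic and disappears when ring C forms, so no configuration has to be controlled anywhere in the route.

## Route

**Step 1**
Reactants: 1 4-bromophenol; 2 1-bromo-3-methylbut-2-ene (prenyl bromide)
Product: 4 4-bromo-2,6-bis(3-methylbut-2-enyl)phenol, via monoprenyl phenol 3 (not isolated)
Conditions: NaH (2 × 1.1 equiv), 2 (2 × 1.1 equiv), toluene, 0 → 25 °C; neutral work-up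
Reagents that add atoms: prenyl bromide CC(C)=CCBr
Why: Ortho C-alkylation of a sodium phenoxide (phenoxide C-prenylation): in toluene the sodium salt of 1 is a tight, aggregated ion pair whose oxygen is shielded, so the allylic bromide is attacked by the ortho carbon and the cyclohexadienone tautomerises back to the phenol. Bromine blocks the para position, and a second round on 3 fills the other ortho position.

**Step 2**
Reactants: 4 4-bromo-2,6-bis(3-methylbut-2-enyl)phenol; 5 3-bromoprop-1-ene (allyl bromide)
Product: 6 5-bromo-1,3-bis(3-methylbut-2-enyl)-2-(prop-2-enyloxy)benzene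
Conditions: 5 (1.5 equiv), K2CO3 (2 equiv), DMF, 25 → 50 °C
Reagents that add atoms: allyl bromide C=CCBr
Why: Williamson ether synthesis; in the polar aprotic solvent the potassium phenoxide reacts at oxygen, and the unhindered allylic bromide is taken even between two ortho substituents. The allyl ether lies para to bromine, so it cannot interfere with the metalation that follows.

**Step 3**
Reactants: 6 5-bromo-1,3-bis(3-methylbut-2-enyl)-2-(prop-2-enyloxy)benzene; 7 N,2-dimethoxy-N-methylacetamide
Product: 10 1-[3,5-bis(3-methylbut-2-enyl)-4-(prop-2-enyloxy)phenyl]-2-methoxyethanone, via aryllithium 8 (not isolated), via lithium hemiaminal chelate 9 (not isolated)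
Conditions: n-BuLi (1.05 equiv), THF, −78 °C; then 7 (1.2 equiv), −78 → 0 °C; aq. NH4Cl
Reagents that add atoms: N,2-dimethoxy-N-methylacetamide COCC(=O)N(C)OC
Why: Bromine–lithium exchange followed by Weinreb ketone synthesis: exchange at −78 °C is far faster than any attack on the allyl ether, and 8 adds to the amide to give the five-membered chelate 9, which holds until the quench and so releases the ketone without a second addition. The amide delivers C2, C3 and the O3 methyl group in one piece.

**Step 4**
Reactants: 10 1-[3,5-bis(3-methylbut-2-enyl)-4-(prop-2-enyloxy)phenyl]-2-methoxyethanone; 11 2,4,6-trifluorobenzoyl chloride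
Product: 13 1-[3,5-bis(3-methylbut-2-enyl)-4-(prop-2-enyloxy)phenyl]-2-methoxy-3-(2,4,6-trifluorophenyl)propane-1,3-dione (racemic, enolisable), via lithium enolate 12 (not isolated)
Conditions: LiN(SiMe3)2 (2.2 equiv), THF, −78 °C; then 11 (1.1 equiv), −78 → 0 °C; aq. NH4Cl
Reagents that add atoms: 2,4,6-trifluorobenzoyl chloride O=C(Cl)c1c(F)cc(F)cc1F
Why: Crossed Claisen-type C-acylation of a ketone lithium enolate with an aroyl chloride: only 10 can enolise, the chelated (Z)-enolate 12 is acylated at carbon by an acid chloride that has no α-hydrogen, and the second equivalent of LiN(SiMe3)2 takes the proton of the more acidic diketone so that no enolate is lost to it. At −78 to 0 °C neither the silylamide nor the lithium diketonate should attack the C–F bonds.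

**Step 5**
Reactants: 13 1-[3,5-bis(3-methylbut-2-enyl)-4-(prop-2-enyloxy)phenyl]-2-methoxy-3-(2,4,6-trifluorophenyl)propane-1,3-dione; 14 prop-2-en-1-ol (allyl alcohol)
Product: 18 2-[3,5-bis(3-methylbut-2-enyl)-4-(prop-2-enyloxy)phenyl]-3-methoxy-5,7-bis(prop-2-enyloxy)-4H-chromen-4-one, via potassium enolate 15 (not isolated), via 5,7-difluoroflavone 16 (not isolated), via 7-allyloxy-5-fluoroflavone 17 (not isolated)
Conditions: K2CO3 (3 equiv), DMF, 25 → 50 °C until 13 is consumed; then NaOCH2CH=CH2 [from NaH (4 equiv) and 14 (10 equiv) in THF], 0 → 60 °C
Reagents that add atoms: allyl alcohol C=CCO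
Why: K2CO3 converts 13 into the enolate 15, whose oxygen on the ring B side adds to a fluorine-bearing ortho carbon of the trifluorophenyl ring to give a Meisenheimer adduct with the charge on the C4 carbonyl; loss of fluoride forms O1–C8a and ring C in 16. This is the intramolecular SNAr closure by which 1-(2-fluoroaryl)-1,3-diketones are turned into flavones, and the two later events are ordinary alkoxide displacements of fluoride from a fluorinated chromone, each again an addition–elimination. Ring C closes at a trigonal carbon in a six-membered mode, 6-endo-trig if the C4a=C8a bond that relays the charge to the carbonyl is counted, the same geometry as the oxa-Michael closure of a chalcone; the other closures open to the enolate, through C3 or through the other oxygen, would be four-membered and do not compete. The two ortho fluorines are equivalent by the symmetry of the 2,4,6-trifluorophenyl group, so the closure has no regiochemical choice to make, and no stereocenter is formed because C3 becomes trigonal. NaOCH2CH=CH2, added only after 13 is consumed, should attack C7 (para to the carbonyl, favoured in the dipolar solvent) to give 17, and on warming C5 (ortho to it) to give 18; the order of these two does not matter because both fluorides end as allyl ethers. The selectivity needed is one of timing: an alkoxide that met the open-chain diketone could cleave it by retro-Claisen fragmentation or replace both ortho fluorines and leave nothing for O1 to displace, and this is prevented by using only the weak, non-nucleophilic carbonate in the first stage. The excess of 14 keeps the alkoxide too weak a base to move the allyl or prenyl double bonds into conjugation, and 60 °C is far below the temperature of an aromatic Claisen rearrangement.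

**Step 6**
Reactants: 18 2-[3,5-bis(3-methylbut-2-enyl)-4-(prop-2-enyloxy)phenyl]-3-methoxy-5,7-bis(prop-2-enyloxy)-4H-chromen-4-one
Product: 19 5,7-dihydroxy-2-[4-hydroxy-3,5-bis(3-methylbut-2-enyl)phenyl]-3-methoxy-4H-chromen-4-one
Conditions: Pd(PPh3)4 (10 mol %), morpholine (12 equiv), THF, 25 °C
Reagents that add atoms: none
Why: Tsuji–Trost type deallylation: zerovalent palladium ionises each aryl allyl ether to a π-allyl palladium cation and a phenoxide, and morpholine takes the allyl group irreversibly as its N-allyl derivative. The medium is neutral to weakly basic and holds no electrophile or hydride, so the prenyl alkenes, which are not allylic ethers, and the ortho-prenyl phenol should remain unchanged.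

## Compound list

1 | 4-bromophenol | Oc1ccc(Br)cc1 | starting material
2 | 1-bromo-3-methylbut-2-ene (prenyl bromide) | CC(C)=CCBr | starting material
3 | 4-bromo-2-(3-methylbut-2-enyl)phenol (not isolated) | CC(C)=CCc1cc(Br)ccc1O | intermediate
4 | 4-bromo-2,6-bis(3-methylbut-2-enyl)phenol | CC(C)=CCc1cc(Br)cc(CC=C(C)C)c1O | intermediate
5 | 3-bromoprop-1-ene (allyl bromide) | C=CCBr | starting material
6 | 5-bromo-1,3-bis(3-methylbut-2-enyl)-2-(prop-2-enyloxy)benzene | C=CCOc1c(CC=C(C)C)cc(Br)cc1CC=C(C)C | intermediate
7 | N,2-dimethoxy-N-methylacetamide | COCC(=O)N(C)OC | starting material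
8 | [3,5-bis(3-methylbut-2-enyl)-4-(prop-2-enyloxy)phenyl]lithium (not isolated) | [Li]c1cc(CC=C(C)C)c(OCC=C)c(CC=C(C)C)c1 | intermediate
9 | lithium 1-[3,5-bis(3-methylbut-2-enyl)-4-(prop-2-enyloxy)phenyl]-2-methoxy-1-[methoxy(methyl)amino]ethanolate (racemic, not isolated) | COCC(O[Li])(N(C)OC)c1cc(CC=C(C)C)c(OCC=C)c(CC=C(C)C)c1 | intermediate
10 | 1-[3,5-bis(3-methylbut-2-enyl)-4-(prop-2-enyloxy)phenyl]-2-methoxyethanone | COCC(=O)c1cc(CC=C(C)C)c(OCC=C)c(CC=C(C)C)c1 | intermediate
11 | 2,4,6-trifluorobenzoyl chloride | O=C(Cl)c1c(F)cc(F)cc1F | starting material
12 | lithium (Z)-1-[3,5-bis(3-methylbut-2-enyl)-4-(prop-2-enyloxy)phenyl]-2-methoxyethen-1-olate (not isolated) | CO/C=C(\O[Li])c1cc(CC=C(C)C)c(OCC=C)c(CC=C(C)C)c1 | intermediate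
13 | 1-[3,5-bis(3-methylbut-2-enyl)-4-(prop-2-enyloxy)phenyl]-2-methoxy-3-(2,4,6-trifluorophenyl)propane-1,3-dione (racemic, enolisable) | COC(C(=O)c1c(F)cc(F)cc1F)C(=O)c1cc(CC=C(C)C)c(OCC=C)c(CC=C(C)C)c1 | intermediate
14 | prop-2-en-1-ol (allyl alcohol) | C=CCO | starting material
15 | potassium 1-[3,5-bis(3-methylbut-2-enyl)-4-(prop-2-enyloxy)phenyl]-2-methoxy-3-oxo-3-(2,4,6-trifluorophenyl)prop-1-en-1-olate (one resonance form, not isolated) | COC(C(=O)c1c(F)cc(F)cc1F)=C([O-])c1cc(CC=C(C)C)c(OCC=C)c(CC=C(C)C)c1.[K+] | intermediate
16 | 2-[3,5-bis(3-methylbut-2-enyl)-4-(prop-2-enyloxy)phenyl]-5,7-difluoro-3-methoxy-4H-chromen-4-one (not isolated) | COc1c(-c2cc(CC=C(C)C)c(OCC=C)c(CC=C(C)C)c2)oc2cc(F)cc(F)c2c1=O | intermediate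
17 | 2-[3,5-bis(3-methylbut-2-enyl)-4-(prop-2-enyloxy)phenyl]-5-fluoro-3-methoxy-7-(prop-2-enyloxy)-4H-chromen-4-one (not isolated) | COc1c(-c2cc(CC=C(C)C)c(OCC=C)c(CC=C(C)C)c2)oc2cc(OCC=C)cc(F)c2c1=O | intermediate
18 | 2-[3,5-bis(3-methylbut-2-enyl)-4-(prop-2-enyloxy)phenyl]-3-methoxy-5,7-bis(prop-2-enyloxy)-4H-chromen-4-one | COc1c(-c2cc(CC=C(C)C)c(OCC=C)c(CC=C(C)C)c2)oc2cc(OCC=C)cc(OCC=C)c2c1=O | intermediate
19 | 5,7-dihydroxy-2-[4-hydroxy-3,5-bis(3-methylbut-2-enyl)phenyl]-3-methoxy-4H-chromen-4-one | COc1c(-c2cc(CC=C(C)C)c(O)c(CC=C(C)C)c2)oc2cc(O)cc(O)c2c1=O | target

## Step count and least certain steps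

Total step count: 6. Longest linear sequence: 6 steps (1 to 19 through steps 1 to 6); 2, 5, 7, 11 and 14 enter as bought reagents.

**Step 5 (key step).**
What may go wrong: the second intermolecular substitution may stall. Once O7 is in place, the C4 carbonyl is a doubly vinylogous ester and activates the C5–F bond only weakly, so the reaction could stop at 17. Forcing it invites three processes: alkoxide addition at C2 with opening of ring C, base-induced migration of the allyl double bonds to prop-1-enyl ethers, and migration of the prenyl double bonds into conjugation with ring B.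
Fallback (ring A oxygens installed before ring closure, Baker–Venkataraman route), setting out from 6 and returning at 18: bromine–lithium exchange on 6 (n-BuLi, THF, −78 °C) and a CO2 quench should give 3,5-bis(3-methylbut-2-enyl)-4-(prop-2-enyloxy)benzoic acid F1. In parallel, the Hoesch reaction of phloroglucinol with methoxyacetonitrile (ZnCl2, HCl, Et2O, then hot water) should give 2-methoxy-1-(2,4,6-trihydroxyphenyl)ethanone F2. Alkylation of F2 with 5 (2 equiv, K2CO3, acetone) at the para and one ortho oxygen, sparing the hydrogen-bonded one, should give 1-[2-hydroxy-4,6-bis(prop-2-enyloxy)phenyl]-2-methoxyethanone F3. Esterification of F3 with F1 (EDC·HCl, DMAP, CH2Cl2) should give 2-(2-methoxyacetyl)-3,5-bis(prop-2-enyloxy)phenyl 3,5-bis(3-methylbut-2-enyl)-4-(prop-2-enyloxy)benzoate F4. LiN(SiMe3)2 in THF should then move the aroyl group from oxygen to the α-carbon (Baker–Venkataraman rearrangement) to give 1-[3,5-bis(3-methylbut-2-enyl)-4-(prop-2-enyloxy)phenyl]-3-[2-hydroxy-4,6-bis(prop-2-enyloxy)phenyl]-2-methoxypropane-1,3-dione F5, and cyclodehydration of F5 in AcOH/NaOAc at 100 °C should close ring C through the phenol oxygen and give 18. This brings back the nucleophilic phloroglucinol ketone and a mildly acidic closure, acceptable only because O4' is still capped, but every event is standard flavone chemistry.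

**Step 1.**
What may go wrong: O-alkylation competing with C-alkylation, a spread over mono- and dialkylated phenols, and acid-triggered closure of the ortho-prenyl phenol to a chroman during work-up or chromatography.
Fallback (two Claisen rearrangements), setting out from 1 and returning at 4: O-alkylation of 1 with tert-butyl 2-methylbut-3-en-2-yl carbonate and Pd(PPh3)4 (THF, 0 °C; the phenoxide attacks the more substituted allyl terminus) should give 1-bromo-4-[(2-methylbut-3-en-2-yl)oxy]benzene F6. Aromatic Claisen rearrangement of F6 (N,N-diethylaniline, 130 °C) moves the group to the ortho carbon with allylic inversion and should give 3, here isolated. The same two operations on 3 should give 4-bromo-1-[(2-methylbut-3-en-2-yl)oxy]-2-(3-methylbut-2-enyl)benzene F7 and then, from F7, the phenol 4. The bromine blocks the para position throughout, so only ortho migration is open.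

**Step 4.**
What may go wrong: acylation of enolate 12 at oxygen, giving an enol ester, or a second acylation of the product enolate.
Fallback (aldol addition and oxidation), setting out from 10 and returning at 13: addition of enolate 12 to 2,4,6-trifluorobenzaldehyde (THF, −78 °C) should give 1-[3,5-bis(3-methylbut-2-enyl)-4-(prop-2-enyloxy)phenyl]-3-hydroxy-2-methoxy-3-(2,4,6-trifluorophenyl)propan-1-one F8 as a mixture of racemic diastereomers. Dess–Martin periodinane (CH2Cl2, NaHCO3, 0 °C) should oxidise F8 to 13. An aldehyde can be attacked only at carbon by the enolate, so the C3–C4 bond is secured before the oxidation level is adjusted.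

**Step 6.**
What may go wrong: transfer of the allyl group from π-allyl palladium to a carbon (C6 or C8) of the liberated, phloroglucinol-like ring A phenoxide in place of the amine, and slow ionisation of the O5 ether next to the carbonyl.
Fallback (isomerisation and hydrolysis), setting out from 18 and returning at 19: [Ir(cod)(PMePh2)2]PF6, activated with H2, in THF should isomerise the three allyl ethers to give 2-[3,5-bis(3-methylbut-2-enyl)-4-(prop-1-enyloxy)phenyl]-3-methoxy-5,7-bis(prop-1-enyloxy)-4H-chromen-4-one F9 (mixture of alkene isomers); the trisubstituted prenyl alkenes are not substrates for this catalyst. Very dilute HCl in aqueous THF at 25 °C should then hydrolyse the enol ethers of F9 to 19 and propanal, under conditions far milder than those that close a prenyl phenol to a chroman.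

## Further compounds

F1 | step 5 | 3,5-bis(3-methylbut-2-enyl)-4-(prop-2-enyloxy)benzoic acid | OC(=O)c1cc(CC=C(C)C)c(OCC=C)c(CC=C(C)C)c1
F2 | step 5 | 2-methoxy-1-(2,4,6-trihydroxyphenyl)ethanone | COCC(=O)c1c(O)cc(O)cc1O
F3 | step 5 | 1-[2-hydroxy-4,6-bis(prop-2-enyloxy)phenyl]-2-methoxyethanone | COCC(=O)c1c(O)cc(OCC=C)cc1OCC=C
F4 | step 5 | 2-(2-methoxyacetyl)-3,5-bis(prop-2-enyloxy)phenyl 3,5-bis(3-methylbut-2-enyl)-4-(prop-2-enyloxy)benzoate | COCC(=O)c1c(OCC=C)cc(OCC=C)cc1OC(=O)c1cc(CC=C(C)C)c(OCC=C)c(CC=C(C)C)c1
F5 | step 5 | 1-[3,5-bis(3-methylbut-2-enyl)-4-(prop-2-enyloxy)phenyl]-3-[2-hydroxy-4,6-bis(prop-2-enyloxy)phenyl]-2-methoxypropane-1,3-dione (racemic, enolisable) | COC(C(=O)c1c(O)cc(OCC=C)cc1OCC=C)C(=O)c1cc(CC=C(C)C)c(OCC=C)c(CC=C(C)C)c1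
F6 | step 1 | 1-bromo-4-[(2-methylbut-3-en-2-yl)oxy]benzene | C=CC(C)(C)Oc1ccc(Br)cc1
F7 | step 1 | 4-bromo-1-[(2-methylbut-3-en-2-yl)oxy]-2-(3-methylbut-2-enyl)benzene | C=CC(C)(C)Oc1ccc(Br)cc1CC=C(C)C
F8 | step 4 | 1-[3,5-bis(3-methylbut-2-enyl)-4-(prop-2-enyloxy)phenyl]-3-hydroxy-2-methoxy-3-(2,4,6-trifluorophenyl)propan-1-one (racemic, mixture of diastereomers) | COC(C(O)c1c(F)cc(F)cc1F)C(=O)c1cc(CC=C(C)C)c(OCC=C)c(CC=C(C)C)c1
F9 | step 6 | 2-[3,5-bis(3-methylbut-2-enyl)-4-(prop-1-enyloxy)phenyl]-3-methoxy-5,7-bis(prop-1-enyloxy)-4H-chromen-4-one (mixture of alkene isomers) | COc1c(-c2cc(CC=C(C)C)c(OC=CC)c(CC=C(C)C)c2)oc2cc(OC=CC)cc(OC=CC)c2c1=O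
A1 | alternative 1 | 2-iodo-1,3,5-tris(methoxymethoxy)benzene | COCOc1cc(OCOC)c(I)c(OCOC)c1
A2 | alternative 1 | carbon monoxide | [C-]#[O+]
A3 | alternative 1 | 2-methoxy-1-[4-(methoxymethoxy)-3,5-bis(3-methylbut-2-enyl)phenyl]ethanone | COCC(=O)c1cc(CC=C(C)C)c(OCOC)c(CC=C(C)C)c1
A4 | alternative 1 | 2-methoxy-1-[4-(methoxymethoxy)-3,5-bis(3-methylbut-2-enyl)phenyl]-3-[2,4,6-tris(methoxymethoxy)phenyl]propane-1,3-dione (racemic, enolisable) | COCOc1cc(OCOC)c(C(=O)C(OC)C(=O)c2cc(CC=C(C)C)c(OCOC)c(CC=C(C)C)c2)c(OCOC)c1
A5 | alternative 2 | 2-[2-formyl-3,5-bis(methoxymethoxy)phenoxy]-2-[4-(methoxymethoxy)-3,5-bis(3-methylbut-2-enyl)phenyl]acetaldehyde (racemic) | O=CC(Oc1cc(OCOC)cc(OCOC)c1C=O)c1cc(CC=C(C)C)c(OCOC)c(CC=C(C)C)c1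
A6 | alternative 2 | samarium diiodide | I[Sm]I
A7 | alternative 2 | 2,3-trans-3,4-cis-2-[4-(methoxymethoxy)-3,5-bis(3-methylbut-2-enyl)phenyl]-5,7-bis(methoxymethoxy)chromane-3,4-diol (racemic, relative configuration drawn) | O[C@@H]1[C@H](O)[C@@H](c2cc(CC=C(C)C)c(OCOC)c(CC=C(C)C)c2)Oc2cc(OCOC)cc(OCOC)c21
A8 | alternative 3 | 6-(2-diazoacetyl)-3-methoxy-2-[4-(methoxymethoxy)-3,5-bis(3-methylbut-2-enyl)phenyl]-4H-pyran-4-one | COc1c(-c2cc(CC=C(C)C)c(OCOC)c(CC=C(C)C)c2)oc(C(=O)C=[N+]=[N-])cc1=O
A9 | alternative 3 | (ethynyloxy)tri(propan-2-yl)silane | C#CO[Si](C(C)C)(C(C)C)C(C)C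
A10 | alternative 3 | 5-hydroxy-3-methoxy-2-[4-(methoxymethoxy)-3,5-bis(3-methylbut-2-enyl)phenyl]-7-[tri(propan-2-yl)silyloxy]-4H-chromen-4-one | COc1c(-c2cc(CC=C(C)C)c(OCOC)c(CC=C(C)C)c2)oc2cc(O[Si](C(C)C)(C(C)C)C(C)C)cc(O)c2c1=O
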